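Atom labels used throughout: ring C1 (CH–O-acyl), C2 (C=O), C3 (C–CH3), C4 (epoxide CH), C5 (CH2), C6 (CH); side chain C7 (oxirane carbon, its CH2 = C14), C8 (C=O), C9=C10, C11 (carbinol). Compound numbers 1–24 are those of the steps below.

## Analysis of the target

The target 24 is a cyclohexanone (C1–C6) fused to an oxirane at C3–C4. It carries the isovalerate on C1, the ketone at C2, a methyl on C3 and, on C6, a 2,2-disubstituted oxirane (C7/C14) acylated by an (E)-4-hydroxy-4-methylpent-2-enoyl unit (C8–C11). There are five stereocentres: C1 (S), C3 (S), C4 (S) and C6 (R) on the ring and C7 (R) outside it. The ring epoxide oxygen and the C6 branch lie on one face and the C1 acyloxy group on the other, so C1 is trans to both. C7 is a quaternary centre in an open chain next to C6, so the ring cannot be trusted to relay its configuration and a reagent has to set it. The sensitive groups are two α,β-epoxy ketones, an α-acyloxy ketone (enolizable C1–H, ester able to migrate or eliminate), an enone and a tertiary allylic alcohol; strong base, hard nucleophiles, reducing metals and strong acid are therefore excluded late. The difficulty is the density of oxygen on C1–C4, the need to tell the two neighbouring oxygens at C1 and C2 apart (ester versus ketone), and the quaternary epoxide. The strategy rests on one feature: C1 and C2 carry vicinal oxygen, C3 a methyl and C6 a carbon branch para to that methyl, which is the pattern of the cis-2,3-dihydrodiol of a para-disubstituted toluene. All six ring carbons, the methyl and both oxygens therefore map onto 4-iodotoluene 1, with the C–I bond as the handle at C6.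

## Retrosynthetic reasoning

24 to 23 to 22: no skeletal bond is cut. The C2 and C8 carbonyls are traced back to carbinols and the C11 hydroxyl to its silyl ether. This keeps the α-acyloxy ketone and both epoxy ketones latent until the end; forward, one non-basic oxidation must convert two secondary alcohols at once, followed by a mild acid deprotection.

22 to 18 and 19: the C8–C9 bond is cut. This is the only convergent junction and it sets the E alkene through a syn hydrometalation of alkyne 19 (via 20 and 21). Aldehyde 18 has no α-hydrogen, so C7 cannot epimerize; the forward addition must distinguish the aldehyde from an ester and two epoxides, and the configuration at C8 is irrelevant.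

18 to 17 to 16: the C7–O and C14–O bonds of the side-chain oxirane are cut. Placing a primary allylic alcohol on C8 allows a reagent-controlled Sharpless epoxidation to set the open-chain quaternary C7, and the same hydroxyl is afterwards the source of the C8 carbonyl.

16 to 14 and 15: the C7–C8 bond is cut. The enol triflate of 14 is a masked C7=C14 that survives acid, silylation, Mitsunobu conditions and a directed epoxidation, so the allylic alcohol can be released only when nothing else competes for the epoxidation reagents. The coupling must come before any epoxy ketone exists.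

14 to 13: the C3–O and C4–O bonds are cut. The free C2 hydroxyl of 13 is allylic to C3=C4 and on the face that the epoxide must occupy, so a directed epoxidation delivers both centres.

13 to 12 to 10 and 11: the C1–O bond is cut. The enzymatic oxygen at C1 has the wrong configuration, and an SN2 esterification with isovaleric acid 11 corrects it and installs the ester in one step. This is done on the cyclohexenol, with C2 masked as a silyl ether in 10, and not on the final α-ketol between two epoxides. 10 comes from diol 9 by monosilylation.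

9 to 8 to 7: the diol is released from the acetonide once C6 is fixed, and the enol triflate O–C7 bond is traced to the methyl ketone 7 through its kinetic enolate. The forward step must enolize toward the methyl group and leave C6–H alone.

7 to 6: the C5–H and C6–H bonds are cut. A conjugate reduction of the dienone saturates only the bond conjugated to the carbonyl, and the cis-fused acetonide decides from which face C6 receives its hydrogen.

6 to 3 and 4 (via 5): the C6–C7 bond is cut at the alkenyl iodide. A two-carbon acyl-anion equivalent brings C7 and C14 together and gives the ketone whose methyl side becomes the enol triflate.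

3 to 2 to 1: the C1–O and C2–O bonds are cut. A single enzymatic cis-dihydroxylation of arene 1 supplies both ring oxygens, two stereocentres, the C3 methyl and the C6 handle; the forward reaction must select one of two mirror-image binding orientations of a para-disubstituted arene.

## Alternatives that were turned down

Alternative 1: The ring is cut at C1–C2 and C5–C6, a Diels–Alder reaction of diene A3 with the chiral β-acyloxyacryloyl imide A2 under Et2AlCl giving cyclohexene A1.
- For it: one step closes the ring, sets C1 and C6 trans through the E dienophile, and already carries the isovalerate on C1 in the final configuration. On this point it is stronger than the chosen route, which needs an inversion at C1.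
- Against it: the β-acyloxy group lowers the reactivity of A2 towards an unactivated diene and can ionize under the Lewis acid. C2 in A1 is a bare methylene, so the ketone has to come from an allylic C–H oxidation that competes with C5 and the methyl group. The C1 ester is β to the C7 carbonyl, so each step that turns the imide into the branched side chain risks E1cB loss of isovalerate.
- Comparison: it delivers two of five stereocentres and none of the oxygen at C2–C4. The chosen route pays one inversion step but has C1 and C2 oxygenated from the first step and uses the C2 alcohol to place the epoxide.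

Alternative 2: The ring is cut at C2–C3, an intramolecular Nozaki–Hiyama–Kishi reaction (CrCl2, catalytic NiCl2) of iodo aldehyde A5 closing cyclohexenol A4.
- For it: the closure creates the C2 carbinol that directs the epoxidation, C1 is carried with the correct configuration from the start, and C6 comes from dependable open-chain chemistry. On the C1 configuration it is again stronger.
- Against it: A5 needs two adjacent stereocentres and a (Z)-trisubstituted alkenyl iodide, which costs most of the step budget before the ring exists. The configuration formed at C2 is not certain to be cis to the C6 arm. The ether on C1 has to be exchanged for the ester, and the two-carbon arm still needs α-methylenation and further steps to reach C7, C14 and C8. It also uses stoichiometric chromium.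
- Comparison: the ring is assembled atom by atom, whereas the chosen route obtains the intact carbocycle with both oxygens in one operation.

Alternative 3: The ring is cut at C1–C6 and C3–C4, an amine-catalysed Michael addition of keto ester A8 to enal A7 followed by acid-mediated aldol condensation and decarboxylation to enone A6.
- For it: it is catalytic, needs no fermentation and reaches a ring with the C2 carbonyl at its final oxidation level, the methyl in place and C6 set in one or two steps. On catalyst simplicity and on the C2 oxidation state it is stronger.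
- Against it: C1 has no oxygen, so an α′-oxygenation trans to the C6 arm is needed. A nucleophilic epoxidation of a 5-substituted cyclohexenone enters anti to that substituent, the wrong face, so the enone must be reduced, epoxidized under hydroxyl direction and re-oxidized. Every later centre depends on the single stereocentre at C6, and the arm needs the same elaboration as in alternative 2.
- Comparison: the chosen route starts with two ring oxygens of defined absolute configuration and a C2 alcohol already on the face the epoxide needs.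

Key step: step 1

## Route

Remark: 22 forms as a mixture of epimers at C8, which is immaterial because C8 becomes a carbonyl in step 15; stannanes 4 and 15 and silyl ether 19 are taken as catalogue compounds.

Step 1
Reactants: 1 4-iodotoluene
Product: 2 (1S,2S)-3-iodo-6-methylcyclohexa-3,5-diene-1,2-diol
Conditions: E. coli JM109 (pDTG601) whole cells expressing toluene dioxygenase, IPTG induction, glucose feed, aerated phosphate buffer pH 7.2, 30 °C; 1 dosed as a solution in liquid paraffin; EtOAc extraction at pH 8
Reagents that add atoms: dioxygen, O=O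
Why: The Rieske dioxygenase takes two electrons from NADH through its reductase and ferredoxin, binds O2 at a mononuclear non-haem ferrous centre and transfers both oxygen atoms to the same face of one arene π-bond, so C1–O and C2–O form cis and the benzene ring is dearomatized to a cyclohexadiene. The closest known reaction type is the toluene-dioxygenase cis-dihydroxylation of halobenzenes and 4-halotoluenes. No ring is closed. Both new stereocentres are set by the enzyme pocket: the larger para substituent, iodine, should occupy the site that holds the substituent of a monosubstituted arene, so the diol forms with the same absolute sense as from iodobenzene, (1S,2S). Position selectivity is not an issue because the C2–C3 and C5–C6 bonds of 1 are equivalent; the selectivity needed is between the iodine-directed and the methyl-directed binding orientation, secured by the size difference between the two groups. Over-oxidation to the catechol is avoided because the host lacks the cis-diol dehydrogenase.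

Step 2
Reactants: 2 (1S,2S)-3-iodo-6-methylcyclohexa-3,5-diene-1,2-diol
Product: 3 (3aS,7aS)-4-iodo-2,2,7-trimethyl-3a,7a-dihydro-1,3-benzodioxole
Conditions: 2,2-dimethoxypropane, p-TsOH·H2O (cat.), acetone, 0 °C to rt; Et3N quench
Reagents that add atoms: 2,2-dimethoxypropane, COC(C)(C)OC
Why: Acid-catalysed transketalization of the cis-diol gives the cis-fused dioxolane, which stops dehydration to phenols and later shields one ring face; no stereocentre is touched.

Step 3
Reactants: 3 (3aS,7aS)-4-iodo-2,2,7-trimethyl-3a,7a-dihydro-1,3-benzodioxole; 4 tributyl(1-ethoxyethenyl)stannane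
Product: 6 1-[(3aR,7aS)-2,2,7-trimethyl-3a,7a-dihydro-1,3-benzodioxol-4-yl]ethan-1-one, via dienyl enol ether 5 (not isolated)
Conditions: PdCl2(PPh3)2 (5 mol%), toluene, 80 °C; then 0.5 M aq. HCl, THF, 0 °C
Reagents that add atoms: water, O
Why: Stille coupling (oxidative addition of zerovalent palladium into the alkenyl C–I bond, transmetalation, reductive elimination) forms C6–C7 and brings C14; brief cold dilute acid hydrolyses the α-alkoxy enol ether to the methyl ketone much faster than it attacks the acetonide.

Step 4
Reactants: 6 1-[(3aR,7aS)-2,2,7-trimethyl-3a,7a-dihydro-1,3-benzodioxol-4-yl]ethan-1-one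
Product: 7 1-[(3aR,4R,7aS)-2,2,7-trimethyl-3a,4,5,7a-tetrahydro-1,3-benzodioxol-4-yl]ethan-1-one
Conditions: Cu(OAc)2·H2O (5 mol%), 1,2-bis(diphenylphosphino)benzene (5 mol%), (Me2HSi)2O, t-BuOH, toluene, 0 °C to rt
Reagents that add atoms: none
Why: Copper-hydride conjugate reduction: hydride goes to the unhindered β-carbon C5 and not to the fully substituted δ-carbon C3, so C3=C4 survives. The copper enolate is then protonated by the bulky alcohol on the convex face, anti to the dioxolane, which should set C6 with its hydrogen anti and the acetyl group syn to the C1 oxygen.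

Step 5
Reactants: 7 1-[(3aR,4R,7aS)-2,2,7-trimethyl-3a,4,5,7a-tetrahydro-1,3-benzodioxol-4-yl]ethan-1-one
Product: 8 1-[(3aR,4R,7aS)-2,2,7-trimethyl-3a,4,5,7a-tetrahydro-1,3-benzodioxol-4-yl]ethenyl trifluoromethanesulfonate
Conditions: LiN(iPr)2 (1.1 equiv), THF, −78 °C; PhNTf2, −78 to 0 °C
Reagents that add atoms: N-phenylbis(trifluoromethanesulfonimide), O=S(=O)(N(c1ccccc1)S(=O)(=O)C(F)(F)F)C(F)(F)F
Why: Kinetic enolization by the hindered amide base at low temperature takes a methyl proton and not the tertiary C6–H, so C6 keeps its configuration; O-sulfonylation of the enolate gives the terminal enol triflate that masks C7=C14.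

Step 6
Reactants: 8 1-[(3aR,4R,7aS)-2,2,7-trimethyl-3a,4,5,7a-tetrahydro-1,3-benzodioxol-4-yl]ethenyl trifluoromethanesulfonate
Product: 9 1-[(1R,5S,6R)-5,6-dihydroxy-4-methylcyclohex-3-en-1-yl]ethenyl trifluoromethanesulfonate
Conditions: AcOH–H2O (4:1), 40 °C
Reagents that add atoms: none
Why: Acid hydrolysis of the ketal; the enol triflate tolerates aqueous acetic acid, and C6 is no longer α to a carbonyl, so the face-shielding acetonide can be given up.

Step 7
Reactants: 9 1-[(1R,5S,6R)-5,6-dihydroxy-4-methylcyclohex-3-en-1-yl]ethenyl trifluoromethanesulfonate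
Product: 10 1-[(1R,5S,6R)-5-[(tert-butyldimethylsilyl)oxy]-6-hydroxy-4-methylcyclohex-3-en-1-yl]ethenyl trifluoromethanesulfonate
Conditions: TBSCl (1.05 equiv), imidazole, DMF, −10 °C
Reagents that add atoms: tert-butyldimethylsilyl chloride, CC(C)(C)[Si](C)(C)Cl
Why: Selective silylation of the more accessible hydroxyl: the allylic, pseudo-equatorial C2–OH should react before the axial C1–OH, which is flanked by two substituted sp3 carbons (C2 and the cis C6 branch), the pattern that governs monosilylation of shikimate-type cis-diols.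

Step 8
Reactants: 10 1-[(1R,5S,6R)-5-[(tert-butyldimethylsilyl)oxy]-6-hydroxy-4-methylcyclohex-3-en-1-yl]ethenyl trifluoromethanesulfonate; 11 3-methylbutanoic acid (isovaleric acid)
Product: 12 (1S,2S,6R)-2-[(tert-butyldimethylsilyl)oxy]-3-methyl-6-{1-[(trifluoromethanesulfonyl)oxy]ethenyl}cyclohex-3-en-1-yl 3-methylbutanoate
Conditions: PPh3, diisopropyl azodicarboxylate, toluene, 0 °C to rt
Reagents that add atoms: none
Why: Mitsunobu esterification: the C1 alkoxyphosphonium ion is displaced by isovalerate in an SN2 step from the face that carries only hydrogen on C2 and C6, which inverts C1 to the configuration of the target and installs the ester in the same step.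

Step 9
Reactants: 12 (1S,2S,6R)-2-[(tert-butyldimethylsilyl)oxy]-3-methyl-6-{1-[(trifluoromethanesulfonyl)oxy]ethenyl}cyclohex-3-en-1-yl 3-methylbutanoate
Product: 13 (1S,2S,6R)-2-hydroxy-3-methyl-6-{1-[(trifluoromethanesulfonyl)oxy]ethenyl}cyclohex-3-en-1-yl 3-methylbutanoate
Conditions: HF·pyridine, pyridine, THF, 0 °C to rt
Reagents that add atoms: none
Why: Fluoride cleavage of the silyl ether in an acidic buffer, which does not promote migration of the neighbouring ester and leaves the enol triflate intact.

Step 10
Reactants: 13 (1S,2S,6R)-2-hydroxy-3-methyl-6-{1-[(trifluoromethanesulfonyl)oxy]ethenyl}cyclohex-3-en-1-yl 3-methylbutanoate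
Product: 14 (1R,2R,3S,4R,6S)-2-hydroxy-1-methyl-4-{1-[(trifluoromethanesulfonyl)oxy]ethenyl}-7-oxabicyclo[4.1.0]heptan-3-yl 3-methylbutanoate
Conditions: VO(acac)2 (5 mol%), t-BuOOH (in decane), CH2Cl2, 0 °C to rt
Reagents that add atoms: tert-butyl hydroperoxide, CC(C)(C)OO
Why: Vanadium-catalysed hydroxyl-directed epoxidation: the peroxide bound to the vanadate ester of the C2 alcohol is delivered to the syn face of the allylic C3=C4 bond, which sets C3 and C4 cis to the C2 oxygen and to the C6 branch. The electron-poor enol triflate alkene has no allylic hydroxyl and is not oxidized.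

Step 11
Reactants: 14 (1R,2R,3S,4R,6S)-2-hydroxy-1-methyl-4-{1-[(trifluoromethanesulfonyl)oxy]ethenyl}-7-oxabicyclo[4.1.0]heptan-3-yl 3-methylbutanoate; 15 (tributylstannyl)methanol
Product: 16 (1R,2R,3S,4S,6S)-2-hydroxy-4-(3-hydroxyprop-1-en-2-yl)-1-methyl-7-oxabicyclo[4.1.0]heptan-3-yl 3-methylbutanoate
Conditions: Pd(PPh3)4 (10 mol%), LiCl, 1,4-dioxane, 90 °C
Reagents that add atoms: none
Why: Stille coupling of the enol triflate with the hydroxymethylstannane forms C7–C8; it is placed before any α,β-epoxy ketone exists, because such groups can isomerize in the presence of zerovalent palladium.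

Step 12
Reactants: 16 (1R,2R,3S,4S,6S)-2-hydroxy-4-(3-hydroxyprop-1-en-2-yl)-1-methyl-7-oxabicyclo[4.1.0]heptan-3-yl 3-methylbutanoate
Product: 17 (1R,2R,3S,4R,6S)-2-hydroxy-4-[(2S)-2-(hydroxymethyl)oxiran-2-yl]-1-methyl-7-oxabicyclo[4.1.0]heptan-3-yl 3-methylbutanoate
Conditions: Ti(OiPr)4 (0.3 equiv), L-(+)-diisopropyl tartrate (0.36 equiv), t-BuOOH, 4 Å molecular sieves, CH2Cl2, −20 °C
Reagents that add atoms: tert-butyl hydroperoxide, CC(C)(C)OO
Why: Sharpless asymmetric epoxidation of the 2-substituted allylic alcohol: the titanium L-(+)-tartrate complex delivers oxygen with the facial sense that turns 2-methylprop-2-en-1-ol into (S)-2-methylglycidol, which here gives the (S)-epoxy alcohol and corresponds to 7R in the target. The reagent and not the ring controls C7, and the ring C2–OH has no alkene left to epoxidize.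

Step 13
Reactants: 17 (1R,2R,3S,4R,6S)-2-hydroxy-4-[(2S)-2-(hydroxymethyl)oxiran-2-yl]-1-methyl-7-oxabicyclo[4.1.0]heptan-3-yl 3-methylbutanoate
Product: 18 (1R,2R,3S,4R,6S)-4-[(2R)-2-formyloxiran-2-yl]-2-hydroxy-1-methyl-7-oxabicyclo[4.1.0]heptan-3-yl 3-methylbutanoate
Conditions: TEMPO (10 mol%), PhI(OAc)2, CH2Cl2, rt
Reagents that add atoms: none
Why: Oxoammonium (TEMPO) oxidation is selective for the primary alcohol; the hindered secondary C2–OH next to the quaternary epoxide carbon is left for step 15, and the quaternary C7 cannot epimerize in the aldehyde.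

Step 14
Reactants: 18 (1R,2R,3S,4R,6S)-4-[(2R)-2-formyloxiran-2-yl]-2-hydroxy-1-methyl-7-oxabicyclo[4.1.0]heptan-3-yl 3-methylbutanoate; 19 trimethyl[(2-methylbut-3-yn-2-yl)oxy]silane
Product: 22 (1R,2R,3S,4R,6S)-2-hydroxy-4-{(2R)-2-[(2E)-1-hydroxy-4-methyl-4-(trimethylsilyloxy)pent-2-en-1-yl]oxiran-2-yl}-1-methyl-7-oxabicyclo[4.1.0]heptan-3-yl 3-methylbutanoate (both C8 carbinol epimers), via alkenylzirconocene chloride 20 (not isolated), via alkenylmethylzinc 21 (not isolated)
Conditions: 19 (3 equiv), Cp2Zr(H)Cl, CH2Cl2, rt; Me2Zn, −65 °C; then 18, 0 °C; aq. NH4Cl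
Reagents that add atoms: none
Why: Hydrozirconation adds Zr–H syn across the terminal alkyne with the metal on the terminal carbon, which fixes the E alkene. Transmetalation to zinc gives an alkenylzinc that adds to the aldehyde but not to esters or epoxides; excess reagent covers the free C2–OH, and the C8 configuration does not matter.

Step 15
Reactants: 22 (1R,2R,3S,4R,6S)-2-hydroxy-4-{(2R)-2-[(2E)-1-hydroxy-4-methyl-4-(trimethylsilyloxy)pent-2-en-1-yl]oxiran-2-yl}-1-methyl-7-oxabicyclo[4.1.0]heptan-3-yl 3-methylbutanoate (both C8 carbinol epimers)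
Product: 23 (1S,3S,4R,6S)-1-methyl-4-{(2R)-2-[(2E)-4-methyl-4-(trimethylsilyloxy)pent-2-enoyl]oxiran-2-yl}-2-oxo-7-oxabicyclo[4.1.0]heptan-3-yl 3-methylbutanoate
Conditions: Dess–Martin periodinane (4 equiv), NaHCO3, CH2Cl2, rt
Reagents that add atoms: none
Why: Dess–Martin oxidation converts both secondary alcohols (C2 and C8) into ketones in one buffered, non-basic operation. The tertiary silyl ether, both epoxides and the C1 ester are spectators, and the C1 ester is equatorial and trans to the C6 branch, the more stable arrangement.

Step 16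
Reactants: 23 (1S,3S,4R,6S)-1-methyl-4-{(2R)-2-[(2E)-4-methyl-4-(trimethylsilyloxy)pent-2-enoyl]oxiran-2-yl}-2-oxo-7-oxabicyclo[4.1.0]heptan-3-yl 3-methylbutanoate
Product: 24 (1S,3S,4R,6S)-4-{(2R)-2-[(2E)-4-hydroxy-4-methylpent-2-enoyl]oxiran-2-yl}-1-methyl-2-oxo-7-oxabicyclo[4.1.0]heptan-3-yl 3-methylbutanoate (CNP0292003.1)
Conditions: AcOH–THF–H2O (3:1:1), 0 °C to rt
Reagents that add atoms: none
Why: Mild acid hydrolysis of the tertiary trimethylsilyl ether; both epoxides are α to carbonyl groups and therefore resist acid-catalysed opening, and no base is present that could epimerize C1 or shift the ester.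

## Compound list

1 | 4-iodotoluene | Cc1ccc(I)cc1 | starting material
2 | (1S,2S)-3-iodo-6-methylcyclohexa-3,5-diene-1,2-diol | O[C@H]1[C@@H](O)C(C)=CC=C1I | intermediate
3 | (3aS,7aS)-4-iodo-2,2,7-trimethyl-3a,7a-dihydro-1,3-benzodioxole | CC1(C)O[C@H]2[C@@H](O1)C(C)=CC=C2I | intermediate
4 | tributyl(1-ethoxyethenyl)stannane | CCCC[Sn](CCCC)(CCCC)C(=C)OCC | starting material
5 | (3aR,7aS)-4-(1-ethoxyethenyl)-2,2,7-trimethyl-3a,7a-dihydro-1,3-benzodioxole | CC1(C)O[C@H]2[C@@H](O1)C(C)=CC=C2C(=C)OCC | intermediate
6 | 1-[(3aR,7aS)-2,2,7-trimethyl-3a,7a-dihydro-1,3-benzodioxol-4-yl]ethan-1-one | CC1(C)O[C@H]2[C@@H](O1)C(C)=CC=C2C(C)=O | intermediate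
7 | 1-[(3aR,4R,7aS)-2,2,7-trimethyl-3a,4,5,7a-tetrahydro-1,3-benzodioxol-4-yl]ethan-1-one | CC1(C)O[C@H]2[C@@H](O1)C(C)=CC[C@H]2C(C)=O | intermediate
8 | 1-[(3aR,4R,7aS)-2,2,7-trimethyl-3a,4,5,7a-tetrahydro-1,3-benzodioxol-4-yl]ethenyl trifluoromethanesulfonate | CC1(C)O[C@H]2[C@@H](O1)C(C)=CC[C@H]2C(=C)OS(=O)(=O)C(F)(F)F | intermediate
9 | 1-[(1R,5S,6R)-5,6-dihydroxy-4-methylcyclohex-3-en-1-yl]ethenyl trifluoromethanesulfonate | O[C@H]1[C@@H](O)C(C)=CC[C@H]1C(=C)OS(=O)(=O)C(F)(F)F | intermediate
10 | 1-[(1R,5S,6R)-5-[(tert-butyldimethylsilyl)oxy]-6-hydroxy-4-methylcyclohex-3-en-1-yl]ethenyl trifluoromethanesulfonate | O[C@H]1[C@@H](O[Si](C)(C)C(C)(C)C)C(C)=CC[C@H]1C(=C)OS(=O)(=O)C(F)(F)F | intermediate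
11 | 3-methylbutanoic acid (isovaleric acid) | CC(C)CC(=O)O | starting material
12 | (1S,2S,6R)-2-[(tert-butyldimethylsilyl)oxy]-3-methyl-6-{1-[(trifluoromethanesulfonyl)oxy]ethenyl}cyclohex-3-en-1-yl 3-methylbutanoate | CC(C)CC(=O)O[C@@H]1[C@@H](O[Si](C)(C)C(C)(C)C)C(C)=CC[C@H]1C(=C)OS(=O)(=O)C(F)(F)F | intermediate
13 | (1S,2S,6R)-2-hydroxy-3-methyl-6-{1-[(trifluoromethanesulfonyl)oxy]ethenyl}cyclohex-3-en-1-yl 3-methylbutanoate | CC(C)CC(=O)O[C@@H]1[C@@H](O)C(C)=CC[C@H]1C(=C)OS(=O)(=O)C(F)(F)F | intermediate
14 | (1R,2R,3S,4R,6S)-2-hydroxy-1-methyl-4-{1-[(trifluoromethanesulfonyl)oxy]ethenyl}-7-oxabicyclo[4.1.0]heptan-3-yl 3-methylbutanoate | CC(C)CC(=O)O[C@@H]1[C@@H](O)[C@@]2(C)O[C@H]2C[C@H]1C(=C)OS(=O)(=O)C(F)(F)F | intermediate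
15 | (tributylstannyl)methanol | OC[Sn](CCCC)(CCCC)CCCC | starting material
16 | (1R,2R,3S,4S,6S)-2-hydroxy-4-(3-hydroxyprop-1-en-2-yl)-1-methyl-7-oxabicyclo[4.1.0]heptan-3-yl 3-methylbutanoate | CC(C)CC(=O)O[C@@H]1[C@@H](O)[C@@]2(C)O[C@H]2C[C@H]1C(=C)CO | intermediate
17 | (1R,2R,3S,4R,6S)-2-hydroxy-4-[(2S)-2-(hydroxymethyl)oxiran-2-yl]-1-methyl-7-oxabicyclo[4.1.0]heptan-3-yl 3-methylbutanoate | CC(C)CC(=O)O[C@@H]1[C@@H](O)[C@@]2(C)O[C@H]2C[C@H]1[C@]3(CO)CO3 | intermediate
18 | (1R,2R,3S,4R,6S)-4-[(2R)-2-formyloxiran-2-yl]-2-hydroxy-1-methyl-7-oxabicyclo[4.1.0]heptan-3-yl 3-methylbutanoate | CC(C)CC(=O)O[C@@H]1[C@@H](O)[C@@]2(C)O[C@H]2C[C@H]1[C@]3(C=O)CO3 | intermediate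
19 | trimethyl[(2-methylbut-3-yn-2-yl)oxy]silane | C#CC(C)(C)O[Si](C)(C)C | starting material
20 | chlorobis(cyclopentadienyl)[(1E)-3-methyl-3-(trimethylsilyloxy)but-1-en-1-yl]zirconium | Cl[Zr](/C=C/C(C)(C)O[Si](C)(C)C)(C1C=CC=C1)C1C=CC=C1 | intermediate
21 | methyl[(1E)-3-methyl-3-(trimethylsilyloxy)but-1-en-1-yl]zinc | C[Zn]/C=C/C(C)(C)O[Si](C)(C)C | intermediate
22 | (1R,2R,3S,4R,6S)-2-hydroxy-4-{(2R)-2-[(2E)-1-hydroxy-4-methyl-4-(trimethylsilyloxy)pent-2-en-1-yl]oxiran-2-yl}-1-methyl-7-oxabicyclo[4.1.0]heptan-3-yl 3-methylbutanoate (both C8 carbinol epimers) | CC(C)CC(=O)O[C@@H]1[C@@H](O)[C@@]2(C)O[C@H]2C[C@H]1[C@]3(C(O)/C=C/C(C)(C)O[Si](C)(C)C)CO3 | intermediate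
23 | (1S,3S,4R,6S)-1-methyl-4-{(2R)-2-[(2E)-4-methyl-4-(trimethylsilyloxy)pent-2-enoyl]oxiran-2-yl}-2-oxo-7-oxabicyclo[4.1.0]heptan-3-yl 3-methylbutanoate | CC(C)CC(=O)O[C@@H]1C(=O)[C@@]2(C)O[C@H]2C[C@H]1[C@]3(C(=O)/C=C/C(C)(C)O[Si](C)(C)C)CO3 | intermediate
24 | (1S,3S,4R,6S)-4-{(2R)-2-[(2E)-4-hydroxy-4-methylpent-2-enoyl]oxiran-2-yl}-1-methyl-2-oxo-7-oxabicyclo[4.1.0]heptan-3-yl 3-methylbutanoate | CC(C)CC(=O)O[C@@H]1C(=O)[C@@]2(C)O[C@H]2C[C@H]1[C@]1(C(=O)/C=C/C(C)(C)O)CO1 | target

## Step count and risks

Total step count: 16. Longest linear sequence: 16 steps (1 to 24); compounds 4, 11, 15 and 19 enter as purchased materials.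

Steps least certain to work:

Step 1 (key step). The likeliest failure is incomplete discrimination between the two para substituents: if methyl competes with iodine for the directing position, part of the substrate is oxidized in the mirror-image orientation and the enantiomeric purity falls. Low conversion of the poorly soluble, membrane-toxic solid and acid-triggered dehydration of the diol during isolation would add to this. The fallback is enrichment by crystallization of a derivative. It sets out from scalemic 2, which is condensed with phenylboronic acid to the cyclic boronate (3aS,7aS)-4-iodo-7-methyl-2-phenyl-3a,7a-dihydro-1,3,2-benzodioxaborole F1. F1 is recrystallized to enantiomeric purity and cleaved by transesterification with propane-1,3-diol, which returns to the route at 2.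

Step 4. The enolate may be protonated from the concave face, or the cis ketone may equilibrate afterwards to the probably more stable trans isomer; loss of the C1 oxygen by β-elimination from the enolate and competing 1,6- or 1,2-hydride delivery are further risks. The fallback replaces kinetic protonation by a thermodynamic lactone trap. It sets out from 3, which is methoxycarbonylated (Pd(OAc)2, PPh3, CO, MeOH, Et3N) to the dienoate methyl (3aR,7aS)-2,2,7-trimethyl-3a,7a-dihydro-1,3-benzodioxole-4-carboxylate F2. The same copper-hydride reduction gives the ester methyl (3aR,7aS)-2,2,7-trimethyl-3a,4,5,7a-tetrahydro-1,3-benzodioxole-4-carboxylate F3 in whatever C6 ratio forms. Aqueous acetic acid and then DBU remove the ketal and equilibrate C6; only the epimer with the carboxyl cis to the C2 hydroxyl can close the bridged lactone (1R,5S,8R)-8-hydroxy-4-methyl-6-oxabicyclo[3.2.1]oct-3-en-7-one F4, so the mixture drains into it. Opening with Me(MeO)NH·HCl and AlMe3 gives the amide (1R,5S,6R)-5,6-dihydroxy-N-methoxy-N,4-dimethylcyclohex-3-ene-1-carboxamide F5, and acetonide formation gives (3aR,4R,7aS)-N-methoxy-N,2,2,7-tetramethyl-3a,4,5,7a-tetrahydro-1,3-benzodioxole-4-carboxamide F6. MeMgBr then returns to the route at 7.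

Step 7. Silylation may occur at the C1 hydroxyl or at both hydroxyls, because the steric difference between the two sites is moderate. The fallback differentiates the diol by oxidation state instead of by protection. It sets out from 9, whose allylic alcohol alone is oxidized with MnO2 to the ketol 1-[(1R,6R)-6-hydroxy-4-methyl-5-oxocyclohex-3-en-1-yl]ethenyl trifluoromethanesulfonate F7. Mitsunobu esterification with 11 inverts the electronically activated, less encumbered C1 to (1S,6R)-3-methyl-2-oxo-6-{1-[(trifluoromethanesulfonyl)oxy]ethenyl}cyclohex-3-en-1-yl 3-methylbutanoate F8. Luche reduction (NaBH4, CeCl3·7H2O, MeOH, −78 °C) by axial hydride delivery gives the equatorial C2 alcohol cis to the C6 branch and returns to the route at 13.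

Step 8. Formation of the alkoxyphosphonium ion at the flanked axial hydroxyl may be slow, and anti elimination towards C6 or ester formation with retention through an acyloxyphosphonium ion may then take over. The fallback separates activation from displacement. It sets out from 10, which is converted with Tf2O and pyridine into 1-[(1R,5S,6R)-5-[(tert-butyldimethylsilyl)oxy]-4-methyl-6-[(trifluoromethanesulfonyl)oxy]cyclohex-3-en-1-yl]ethenyl trifluoromethanesulfonate F9. The secondary triflate is displaced with cesium 3-methylbutanoate (from 11 and Cs2CO3) and 18-crown-6 in toluene, which returns to the route at 12.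

Step 12. The C6 stereocentre next to the alkene may oppose the tartrate (mismatched double diastereoselection), the ring hydroxyl may bind titanium and slow turnover, and the 2,2-disubstituted epoxy alcohol may be opened by titanium alkoxide. The fallback changes from electrophilic, titanium-directed epoxidation of the alcohol to amine-catalysed nucleophilic epoxidation of the enal. It sets out from 16, which is oxidized with MnO2 to (1R,2R,3S,4S,6S)-2-hydroxy-1-methyl-4-(3-oxoprop-1-en-2-yl)-7-oxabicyclo[4.1.0]heptan-3-yl 3-methylbutanoate F10. Epoxidation with aqueous H2O2 and a 9-amino-9-deoxy-epi-cinchona alkaloid salt, using the pseudo-enantiomer that gives the 7R epoxide, returns to the route at 18.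

## Further compounds

F1 | step 1 | (3aS,7aS)-4-iodo-7-methyl-2-phenyl-3a,7a-dihydro-1,3,2-benzodioxaborole | c1ccccc1B1O[C@H]2[C@@H](O1)C(C)=CC=C2I
F2 | step 4 | methyl (3aR,7aS)-2,2,7-trimethyl-3a,7a-dihydro-1,3-benzodioxole-4-carboxylate | CC1(C)O[C@H]2[C@@H](O1)C(C)=CC=C2C(=O)OC
F3 | step 4 | methyl (3aR,7aS)-2,2,7-trimethyl-3a,4,5,7a-tetrahydro-1,3-benzodioxole-4-carboxylate (both C4 epimers) | CC1(C)O[C@H]2[C@@H](O1)C(C)=CCC2C(=O)OC
F4 | step 4 | (1R,5S,8R)-8-hydroxy-4-methyl-6-oxabicyclo[3.2.1]oct-3-en-7-one | O[C@H]1[C@@H]2C(C)=CC[C@H]1C(=O)O2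
F5 | step 4 | (1R,5S,6R)-5,6-dihydroxy-N-methoxy-N,4-dimethylcyclohex-3-ene-1-carboxamide | O[C@H]1[C@@H](O)C(C)=CC[C@H]1C(=O)N(C)OC
F6 | step 4 | (3aR,4R,7aS)-N-methoxy-N,2,2,7-tetramethyl-3a,4,5,7a-tetrahydro-1,3-benzodioxole-4-carboxamide | CC1(C)O[C@H]2[C@@H](O1)C(C)=CC[C@H]2C(=O)N(C)OC
F7 | step 7 | 1-[(1R,6R)-6-hydroxy-4-methyl-5-oxocyclohex-3-en-1-yl]ethenyl trifluoromethanesulfonate | O[C@H]1C(=O)C(C)=CC[C@H]1C(=C)OS(=O)(=O)C(F)(F)F
F8 | step 7 | (1S,6R)-3-methyl-2-oxo-6-{1-[(trifluoromethanesulfonyl)oxy]ethenyl}cyclohex-3-en-1-yl 3-methylbutanoate | CC(C)CC(=O)O[C@@H]1C(=O)C(C)=CC[C@H]1C(=C)OS(=O)(=O)C(F)(F)F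
F9 | step 8 | 1-[(1R,5S,6R)-5-[(tert-butyldimethylsilyl)oxy]-4-methyl-6-[(trifluoromethanesulfonyl)oxy]cyclohex-3-en-1-yl]ethenyl trifluoromethanesulfonate | FC(F)(F)S(=O)(=O)O[C@H]1[C@@H](O[Si](C)(C)C(C)(C)C)C(C)=CC[C@H]1C(=C)OS(=O)(=O)C(F)(F)F
F10 | step 12 | (1R,2R,3S,4S,6S)-2-hydroxy-1-methyl-4-(3-oxoprop-1-en-2-yl)-7-oxabicyclo[4.1.0]heptan-3-yl 3-methylbutanoate | CC(C)CC(=O)O[C@@H]1[C@@H](O)[C@@]2(C)O[C@H]2C[C@H]1C(=C)C=O
A1 | alternative 1 | (1R,6R)-6-[(4R)-4-benzyl-2-oxooxazolidine-3-carbonyl]-3-methylcyclohex-3-en-1-yl 3-methylbutanoate | CC(C)CC(=O)O[C@@H]1CC(C)=CC[C@H]1C(=O)N2C(=O)OC[C@H]2Cc3ccccc3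
A2 | alternative 1 | (4R)-4-benzyl-3-[(2E)-3-(3-methylbutanoyloxy)prop-2-enoyl]-1,3-oxazolidin-2-one | CC(C)CC(=O)O/C=C/C(=O)N1C(=O)OC[C@H]1Cc1ccccc1
A3 | alternative 1 | 2-methylbuta-1,3-diene (isoprene) | C=CC(C)=C
A4 | alternative 2 | 5-[2-(tert-butyldimethylsilyloxy)ethyl]-6-(4-methoxybenzyloxy)-2-methylcyclohex-2-en-1-ol, configured as in the SMILES | COc1ccc(CO[C@@H]2[C@@H](O)C(C)=CC[C@H]2CCO[Si](C)(C)C(C)(C)C)cc1
A5 | alternative 2 | (5Z)-3-[2-(tert-butyldimethylsilyloxy)ethyl]-6-iodo-2-(4-methoxybenzyloxy)hept-5-enal, configured as in the SMILES | COc1ccc(CO[C@H](C=O)[C@H](CCO[Si](C)(C)C(C)(C)C)C/C=C(/C)I)cc1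
A6 | alternative 3 | (5S)-5-[2-(tert-butyldiphenylsilyloxy)ethyl]-2-methylcyclohex-2-en-1-one | C1C(=O)C(C)=CC[C@H]1CCO[Si](c2ccccc2)(c2ccccc2)C(C)(C)C
A7 | alternative 3 | (2E)-5-(tert-butyldiphenylsilyloxy)pent-2-enal | O=C/C=C/CCO[Si](c1ccccc1)(c1ccccc1)C(C)(C)C
A8 | alternative 3 | tert-butyl 3-oxopentanoate | CCC(=O)CC(=O)OC(C)(C)C
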